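In a one-step world L would turn straight into X.E and one rate constant would tell the flask, but here X.E needs X and E together, and neither is charged.

    G → E (k1 = 0.0786 s⁻¹)
    L ⇌ X (K2 = 2.0, k2 = 0.0203 s⁻¹)
    E → Q (k3 = 0.00947 s⁻¹)
    X + E → X.E (k4 = 130 M⁻¹ s⁻¹)
    2 X → X2 (k5 = 3.06 M⁻¹ s⁻¹)
    X.E ⇌ D (K6 = 15.6, k6 = 0.0275 s⁻¹)

- Monday's: L 1.0 mM; G 1.20 mM; time 20 s
- Thursday's: L 1.0 mM; G 3.00 mM; time 20 s

* which of the two there is more of at the end, Monday's (D / X.E)
* which of the two there is more of at the end, Thursday's (D / X.E)
* final X.E, as a percentage of the L charged, in Monday's
* final X.E, as a percentage of the L charged, in Thursday's

- percent here means L units held: one X2 counts as two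
- where a step has two of a species, its rate is k times that concentration squared, and two are used at each turn
- run time (Monday's): 20 s

We follow one rate, the flow of L towards X.E, in fractions of the charge of L. At the start L gives X at 0.0203 s⁻¹, and kept up over 20 s that would pass 40.6% of the charge.

The first slowing is the wait for a partner. Early on, X and E both grow in proportion to time, so capture, a product of the two, grows as the square of time until it meets the supply from L. That moment is one over the square root of the capture constant times the constant of G's loss times the charge of G: 9.03 s in Monday's and 5.71 s in Thursday's. We call it the crossing time. Both lie inside the run, so in this estimate we let capture keep up with the supply from L after the crossing, and the flow counts for the remaining part of the run, a factor 0.548 in Monday's and 0.714 in Thursday's.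

The second slowing is the fall of L itself, which at the middle of that window is a factor 0.745 in Monday's and 0.770 in Thursday's. The third is the passage to D: X.E made in the window has waited for half of it on average, so a factor 0.849 in Monday's and 0.804 in Thursday's stays X.E. We leave out the return of X to L.

Multiplied up, our reckoning gives 14.1% of the charge as X.E in Monday's and 18.0% in Thursday's, with X.E ahead of D in both.

The forecast agrees with us on which stands ahead but differs in the amounts: it says X.E for Monday's and X.E for Thursday's, with 13% and 19%, and its ground is this: “X.E has had too little time to pass into D”.

The flask gives X.E ahead in both: 13.9% against 2.77% of D in Monday's, 21.0% against 4.79% in Thursday's.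

In Monday's, half of the capture's turnover up to the end was done by 13.5 s, later than the reckoned crossing, and the 6.50 s from then to the end are shorter than the 25 s half-life of X.E by the forward rate of its loss to D. A neighbour like Monday's but with 2.0 mM of G has an earlier reckoned crossing, at 7.00 s, and ends with 18.2% as X.E and 9.66% as X, where Monday's holds 13.9% and 14.6%.

The constants were chosen freely; the result is computed.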